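At the last readings of the simulated runs the open intermediate stood at the converted fraction of the substrate minus a small fraction that had leaked on to product, so I reckoned the large term first and then the correction by itself.

| setting | epsilon | alpha | zeta | Saturday's | Sunday's | Thursday's |
|---|---|---|---|---|---|---|
| substrate | 6.7 mM | 15 mM | 10 mM | 10 mM | 10 mM | 10 mM |
| reagent | 25 mM | 25 mM | 12 mM | 25.0 mM | 25.0 mM | 25.0 mM |
| gas | 0.36 mM (held) | 0.36 mM (held) | 0.36 mM (held) | 0.36 mM (held) | 0.36 mM (held) | 0.36 mM (held) |
| temperature | 75 °C | 100 °C | 75 °C | 80 °C | 120 °C | 100 °C |
| remark | run made earlier | run made earlier | run made earlier |  |  |  |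
| time |  |  |  | 2.5 h | 2.5 h | 2.5 h |

epsilon run (percent of the substrate charged)

| time / h | open intermediate / % | product / % | substrate / % |
|---|---|---|---|
| 0.333 | 10.9 | 0 | 90.5 |
| 0.833 | 23.2 | 0.5 | 77.8 |
| 1.50 | 35.3 | 0.4 | 63.6 |
| 2.50 | 50.6 | 0.9 | 48.1 |

alpha run (percent of the substrate charged)

| time / min | open intermediate / % | product / % | substrate / % |
|---|---|---|---|
| 8.00 | 14.6 | 0 | 85.4 |
| 20.0 | 31.6 | 0.3 | 68.2 |
| 30.0 | 41.9 | 0.7 | 58.5 |
| 60.0 | 60.5 | 1.7 | 37.9 |

zeta run (percent of the substrate charged)

| time / h | open intermediate / % | product / % | substrate / % |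
|---|---|---|---|
| 0.200 | 3.2 | 0 | 97.5 |
| 0.500 | 7.1 | 0.5 | 92.5 |
| 1.00 | 12.9 | 0.4 | 87.4 |
| 2.50 | 27.0 | 0 | 71.5 |

(readings scatter by 0.5 percentage points)

- at the start none of the gas is in solution
- a reading or a percentage of product counts all its forms, free or not

- the best flask by amount of open intermediate, in percent of the substrate charged; "all alike" if 1.5 percentage points covers them all (Saturday's / Sunday's / Thursday's / all alike)
- amount of open intermediate at the end, in percent of the substrate charged, Saturday's
- amount of open intermediate at the end, in percent of the substrate charged, Sunday's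
- amount of open intermediate at the end, in percent of the substrate charged, Thursday's

The nearest simulated run to Thursday's flask is the alpha run, at the same temperature and reagent, but the alpha run charged 0.600 of substrate per reagent, more than the 0.400 of Thursday's. The apparent first-order constant of the alpha run sagged from 1.18 h⁻¹ at the first reading to 0.970 h⁻¹ at the last. I read that sag as reagent being spent, and I assumed one reagent for each substrate converted, so Thursday's flask should lose less of its rate. With that balance the pseudo-first-order constant at full reagent came to 1.26 h⁻¹ from the alpha run and 0.318 h⁻¹ from the epsilon run. Stepping it geometrically with temperature, I expected substrate fractions left of 40.7% on Saturday's, 9.65% on Thursday's and 0.204% on Sunday's.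

For the correction, let τ be minus the logarithm of the substrate fraction left and X the converted fraction. I assumed a leak in proportion to the open intermediate, with a first-order constant in fixed ratio to that of substrate loss, and this gives product equal to that ratio times τ−X. The last reading of the alpha run gives 0.0487 for this leak ratio, product divided by τ−X, a selectivity factor of the leak against substrate loss. The epsilon run gives 0.0423, alike within the scatter, so I carried the ratio across temperature. Conversion minus correction gave me 57.8% for Saturday's, 74.5% for Sunday's and 83.4% for Thursday's, which I took as the best flask.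

The forecast read a sag at the same temperature as “product inhibition or catalyst decay” and named Thursday's too, with 57%, 68% and 79% for Saturday's, Sunday's and Thursday's, lower than mine on Sunday's and on Thursday's.

Thursday's gave 85.1%, ahead of Sunday's 80.7% and Saturday's 58.4%.

    substrate + reagent → open intermediate (k = 0.0140 M⁻¹ s⁻¹, Ea = 60.0 kJ mol⁻¹)
    reagent + partner → second intermediate (k = 0.00850 M⁻¹ s⁻¹, Ea = 91.0 kJ mol⁻¹)
    open intermediate + second intermediate → product (k = 0.530 M⁻¹ s⁻¹, Ea = 63.0 kJ mol⁻¹)
    crystals ⇌ product, rate k4*(cs4 - [product]) while solid is left; crystals form when [product] > cs4 (solubility = 2.00 mM, k = 0.00380 s⁻¹)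
    gas ⇌ partner, rate k5*(csat - [partner]) (kL = 0.300 s⁻¹)
    (constants at 100 °C)

At 2.50 h Thursday's held 9.96% of its substrate and 4.93% as product, while the leak ratio on that conversion gives 6.85%. On Sunday's, at a conversion of 99.5%, the same leak ratio gives 20.6% of product, and Sunday's flask held 18.8%.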